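## Retrosynthetic overview

- **Feature:** the benzofuran carbocycle reads C7(OH), C6(H), C5(CH2 of the linker), C4(prenyl), and is closed by the furan carbons C3a and C7a. These positions correspond to a carbonyl carbon, the CH and C(alkyl) of a terminal alkyne, a carbon holding both prenyl and 3-furyl, and furan C3/C2.
- **Disconnections:** (a) the two aryl O–Si bonds. (b) C7–C7a (retro-6π, then retro-4π), back to a 4-(3-furyl)-4-prenyl-3-alkylcyclobut-2-enone. (c) C7–C6 and C5–C4 (retro-[2+2]), to an α-prenylated 3-furylacetamide (as its keteniminium ion) and a ring A pent-4-ynyl arene.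
- **Ring A fragment:** 2,4-dihydroxybenzaldehyde is O-prenylated and an aromatic Claisen shift to C5 sets the 1,1-dimethylallyl group. Homopropargyl Grignard addition and benzylic deoxygenation then give the linker and the alkyne.
- **Ring order:** ring A and the furan are bought. The four-membered ring is made in step 10, which also joins the two halves. Step 11 expands it into the benzene ring of the benzofuran.

Key step: step 11

Abbreviations: TBS = tert-butyldimethylsilyl; Ar = 2,4-bis(tert-butyldimethylsilyloxy)-5-(2-methylbut-3-en-2-yl)phenyl.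

Remark: the target has no stereocentre and no stereogenic double bond, so every chiral intermediate is carried as a racemate.

## Route

Step 1
Reactants: 1 2,4-dihydroxybenzaldehyde; 2 prenyl bromide (1-bromo-3-methylbut-2-ene)
Product: 3 2-hydroxy-4-(3-methylbut-2-en-1-yloxy)benzaldehyde
Conditions: K2CO3 (1.1 equiv), acetone, 56 °C
Reagents that add atoms: none
Why: Williamson ether synthesis, in which the 2-OH is held in a hydrogen bond to the formyl oxygen, so about one equivalent of carbonate deprotonates only the free, more acidic 4-OH, which displaces bromide at the primary allylic carbon (SN2).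

Step 2
Reactants: 3 2-hydroxy-4-(3-methylbut-2-en-1-yloxy)benzaldehyde
Product: 4 2-(tert-butyldimethylsilyloxy)-4-(3-methylbut-2-en-1-yloxy)benzaldehyde
Conditions: TBSCl, imidazole, DMF, 25 °C
Reagents that add atoms: tert-butyldimethylsilyl chloride, CC(C)(C)[Si](C)(C)Cl
Why: Imidazole-promoted O-silylation of a phenol, which removes the OH to formyl chelate that would steer the coming rearrangement to C3 and sets a bulky group beside C3.

Step 3
Reactants: 4 2-(tert-butyldimethylsilyloxy)-4-(3-methylbut-2-en-1-yloxy)benzaldehyde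
Product: 6 4-hydroxy-5-(2-methylbut-3-en-2-yl)-2-(tert-butyldimethylsilyloxy)benzaldehyde, via Claisen dienone 5 (not isolated)
Conditions: PhNEt2, 190 °C, Ar
Reagents that add atoms: none
Why: Aromatic Claisen rearrangement, a [3,3]-sigmatropic shift with allyl inversion that turns the O-prenyl group into a C-bound 1,1-dimethylallyl group and ends with enolisation of dienone 5, and of the two ortho sites only C5 can take the new quaternary carbon without clashing with the silyloxy group next to C3.

Step 4
Reactants: 6 4-hydroxy-5-(2-methylbut-3-en-2-yl)-2-(tert-butyldimethylsilyloxy)benzaldehyde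
Product: 7 2,4-bis(tert-butyldimethylsilyloxy)-5-(2-methylbut-3-en-2-yl)benzaldehyde
Conditions: TBSCl, imidazole, DMAP (cat.), DMF, 40 °C
Reagents that add atoms: tert-butyldimethylsilyl chloride, CC(C)(C)[Si](C)(C)Cl
Why: O-silylation of the acidic para-formyl phenol, run warm because of the neighbouring tert-alkyl group, which also converges any material whose silyl group moved between the two phenols during the thermolysis.

Step 5
Reactants: 7 2,4-bis(tert-butyldimethylsilyloxy)-5-(2-methylbut-3-en-2-yl)benzaldehyde; 8 (4-bromobut-1-yn-1-yl)trimethylsilane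
Product: 10 1-Ar-5-(trimethylsilyl)pent-4-yn-1-ol (racemic), via Grignard reagent 9 (not isolated)
Conditions: 8, Mg, I2 (cat.), THF, 40 °C; then 7, THF, −78 to −20 °C; aq. NH4Cl
Reagents that add atoms: none
Why: Grignard addition to a non-enolisable aromatic aldehyde, in which the alkynyl silane masks the acidic alkyne C–H, the low temperature and cold quench hold back migration of the ortho silyl group to the new alkoxide, and the racemic carbinol centre is erased in step 6.

Step 6
Reactants: 10 1-Ar-5-(trimethylsilyl)pent-4-yn-1-ol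
Product: 11 (5-Ar-pent-1-yn-1-yl)trimethylsilane
Conditions: Et3SiH (3 equiv), CF3CO2H (3 equiv, added last), CH2Cl2, −40 to 0 °C; aq. NaHCO3
Reagents that add atoms: none
Why: Ionic hydrogenation (Kursanov–Parnes reduction), in which the ortho and para silyloxy groups let the benzylic C–O bond ionise under mild acid in the cold and the silane delivers hydride to that carbon, while the monosubstituted vinyl group, the silylalkyne and the acid-tolerant aryl silyl ethers stay untouched.

Step 7
Reactants: 11 (5-Ar-pent-1-yn-1-yl)trimethylsilane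
Product: 12 1-(pent-4-yn-1-yl)-2,4-bis(tert-butyldimethylsilyloxy)-5-(2-methylbut-3-en-2-yl)benzene
Conditions: AgNO3 (10 mol %), CH2Cl2/MeOH/H2O, 25 °C
Reagents that add atoms: none
Why: Silver-catalysed protiodesilylation of a 1-(trimethylsilyl)alkyne, in which monovalent silver binds the triple bond and labilises only the C(sp)–Si bond toward water, whereas the usual basic methanolysis would strip the aryl silyl ethers.

Step 8
Reactants: 13 2-(furan-3-yl)acetic acid
Product: 15 2-(furan-3-yl)-N,N-dimethylacetamide, via acylimidazole 14 (not isolated)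
Conditions: CDI, THF, 25 °C; then Me2NH (2 M in THF), 25 °C
Reagents that add atoms: dimethylamine, CNC
Why: Amide coupling through the acylimidazole, run under neutral conditions that spare the acid-sensitive furan.

Step 9
Reactants: 15 2-(furan-3-yl)-N,N-dimethylacetamide; 2 prenyl bromide
Product: 17 2-(furan-3-yl)-N,N,5-trimethylhex-4-enamide (racemic), via lithium enolate 16 (not isolated)
Conditions: LDA (1.05 equiv), THF, −78 °C; then 2, −78 to 0 °C
Reagents that add atoms: none
Why: Alkylation of a furyl-stabilised tertiary amide enolate with a reactive primary allylic bromide (SN2), giving a racemic α-centre that becomes sp2 again in step 10.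

Step 10
Reactants: 12 1-(pent-4-yn-1-yl)-2,4-bis(tert-butyldimethylsilyloxy)-5-(2-methylbut-3-en-2-yl)benzene; 17 2-(furan-3-yl)-N,N,5-trimethylhex-4-enamide
Product: 20 3-(3-Ar-propyl)-4-(furan-3-yl)-4-(3-methylbut-2-en-1-yl)cyclobut-2-en-1-one (racemic), via keteniminium triflate 18 (not isolated), via cyclobutene iminium triflate 19 (not isolated)
Conditions: 17 (1.3 equiv), Tf2O, CH2Cl2, −25 °C; then 12, 2,4,6-collidine, −25 to 25 °C; then aq. NaHCO3, 25 °C
Reagents that add atoms: water, O
Why: Ghosez keteniminium–alkyne [2+2] cycloaddition, in which O-triflation and collidine-induced elimination give 18, its central carbon is attacked by the terminal alkyne carbon and the developing vinyl cation on the internal carbon closes onto the former α-carbon, so that H sits at C2 and the linker at C3 of the racemic cyclobutenone released on hydrolysis of 19; complete pre-activation keeps every furan and prenyl group next to a cationic centre and hence poorly nucleophilic, the vinyl group of 12 is shielded by its quaternary neighbour, the one-carbon tether rules out intramolecular capture by the prenyl bond, and staying at or below 25 °C avoids electrocyclic opening of 19 before nitrogen is exchanged for oxygen.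

Step 11
Reactants: 20 3-(3-Ar-propyl)-4-(furan-3-yl)-4-(3-methylbut-2-en-1-yl)cyclobut-2-en-1-one
Product: 23 5-(3-Ar-propyl)-4-(3-methylbut-2-en-1-yl)-1-benzofuran-7-ol, via (Z)-dienylketene 21 (not isolated), via 7aH-benzofuranone tautomer 22 (not isolated)
Conditions: xylenes (0.01 M, degassed), 140 °C
Reagents that add atoms: none
Why: Heat breaks the C1–C4 bond of 20 in a conrotatory 4π ring opening to dienylketene 21, whose ketene carbon bonds to furan C2 in a disrotatory 6π electrocyclisation (new C7–C7a bond, six-membered ring C7–C6–C5–C4–C3a–C7a) to give 22, and transfer of the 7a-hydrogen to oxygen gives the aromatic phenol 23. The closest known reaction type is the thermal ring expansion of 4-aryl- and 4-heteroarylcyclobutenones to fused phenols (Smith–Hoehn reaction, Danheiser benzannulation, Moore rearrangement), and the 4-alkyl-4-(3-furyl) pattern without a 4-oxygen substituent is an untested member of that class. No stereocentre has to be controlled, since the quaternary C4 of 20 and C7a of 22 both end as sp2 carbons. Site selectivity on the furan follows from bond localisation: only C2=C3 completes a hexatriene with the ketene C=C and the C5=C4 alkene, whereas C3–C4 is formally a single bond. The step also needs furyl rather than prenyl to end cis to the ketene; the prenyl-inward isomer can re-close to 20, and the small resonance energy of furan makes the aromatising closure fast. The irreversible exits of that isomer, ketene–alkene [2+2] with the prenyl bond and a 1,5-hydrogen shift from its CH2 group, require more ordered transition states, so high temperature should disfavour them, and high dilution should keep 23 from being acylated by 21.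

Step 12
Reactants: 23 5-(3-Ar-propyl)-4-(3-methylbut-2-en-1-yl)-1-benzofuran-7-ol
Product: 24 4-{3-[7-hydroxy-4-(3-methylbut-2-en-1-yl)-1-benzofuran-5-yl]propyl}-6-(2-methylbut-3-en-2-yl)benzene-1,3-diol (CNP0288359.0)
Conditions: Bu4NF (2.5 equiv), AcOH (2.5 equiv), THF, 0 °C, Ar
Reagents that add atoms: none
Why: Fluoride-induced cleavage of aryl silyl ethers driven by Si–F bond formation, with acetic acid buffering the phenoxides so that the oxidation-prone triphenol and its acid-sensitive allyl groups are released near neutrality.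

## Compound list

1 | 2,4-dihydroxybenzaldehyde | O=Cc1ccc(O)cc1O | starting material
2 | prenyl bromide (1-bromo-3-methylbut-2-ene) | CC(C)=CCBr | starting material
3 | 2-hydroxy-4-(3-methylbut-2-en-1-yloxy)benzaldehyde | O=Cc1ccc(OCC=C(C)C)cc1O | intermediate
4 | 2-(tert-butyldimethylsilyloxy)-4-(3-methylbut-2-en-1-yloxy)benzaldehyde | O=Cc1ccc(OCC=C(C)C)cc1O[Si](C)(C)C(C)(C)C | intermediate
5 | 4-oxo-5-(2-methylbut-3-en-2-yl)-2-(tert-butyldimethylsilyloxy)cyclohexa-1(6),2-diene-1-carbaldehyde (arene numbering kept, racemic, not isolated) | O=CC1=CC(C(C)(C)C=C)C(=O)C=C1O[Si](C)(C)C(C)(C)C | intermediate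
6 | 4-hydroxy-5-(2-methylbut-3-en-2-yl)-2-(tert-butyldimethylsilyloxy)benzaldehyde | O=Cc1cc(C(C)(C)C=C)c(O)cc1O[Si](C)(C)C(C)(C)C | intermediate
7 | 2,4-bis(tert-butyldimethylsilyloxy)-5-(2-methylbut-3-en-2-yl)benzaldehyde | O=Cc1cc(C(C)(C)C=C)c(O[Si](C)(C)C(C)(C)C)cc1O[Si](C)(C)C(C)(C)C | intermediate
8 | (4-bromobut-1-yn-1-yl)trimethylsilane | C[Si](C)(C)C#CCCBr | starting material
9 | [4-(trimethylsilyl)but-3-yn-1-yl]magnesium bromide (not isolated) | C[Si](C)(C)C#CCC[Mg]Br | intermediate
10 | 1-[2,4-bis(tert-butyldimethylsilyloxy)-5-(2-methylbut-3-en-2-yl)phenyl]-5-(trimethylsilyl)pent-4-yn-1-ol (racemic) | C[Si](C)(C)C#CCCC(O)c1cc(C(C)(C)C=C)c(O[Si](C)(C)C(C)(C)C)cc1O[Si](C)(C)C(C)(C)C | intermediate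
11 | {5-[2,4-bis(tert-butyldimethylsilyloxy)-5-(2-methylbut-3-en-2-yl)phenyl]pent-1-yn-1-yl}trimethylsilane | C[Si](C)(C)C#CCCCc1cc(C(C)(C)C=C)c(O[Si](C)(C)C(C)(C)C)cc1O[Si](C)(C)C(C)(C)C | intermediate
12 | 1-(pent-4-yn-1-yl)-2,4-bis(tert-butyldimethylsilyloxy)-5-(2-methylbut-3-en-2-yl)benzene | C#CCCCc1cc(C(C)(C)C=C)c(O[Si](C)(C)C(C)(C)C)cc1O[Si](C)(C)C(C)(C)C | intermediate
13 | 2-(furan-3-yl)acetic acid | OC(=O)Cc1ccoc1 | starting material
14 | 2-(furan-3-yl)-1-(imidazol-1-yl)ethan-1-one (not isolated) | O=C(Cc1ccoc1)n1ccnc1 | intermediate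
15 | 2-(furan-3-yl)-N,N-dimethylacetamide | CN(C)C(=O)Cc1ccoc1 | intermediate
16 | lithium enolate of 15 (not isolated) | CN(C)C(O[Li])=Cc1ccoc1 | intermediate
17 | 2-(furan-3-yl)-N,N,5-trimethylhex-4-enamide (racemic) | CN(C)C(=O)C(CC=C(C)C)c1ccoc1 | intermediate
18 | N-[2-(furan-3-yl)-5-methylhexa-1,4-dien-1-ylidene]-N-methylmethanaminium triflate (not isolated) | C[N+](C)=C=C(CC=C(C)C)c1ccoc1.[O-]S(=O)(=O)C(F)(F)F | intermediate
19 | N-[3-(3-Ar-propyl)-4-(furan-3-yl)-4-(3-methylbut-2-en-1-yl)cyclobut-2-en-1-ylidene]-N-methylmethanaminium triflate (racemic, not isolated) | C[N+](C)=C1C=C(CCCc2cc(C(C)(C)C=C)c(O[Si](C)(C)C(C)(C)C)cc2O[Si](C)(C)C(C)(C)C)C1(CC=C(C)C)c1ccoc1.[O-]S(=O)(=O)C(F)(F)F | intermediate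
20 | 3-(3-Ar-propyl)-4-(furan-3-yl)-4-(3-methylbut-2-en-1-yl)cyclobut-2-en-1-one (racemic) | O=C1C=C(CCCc2cc(C(C)(C)C=C)c(O[Si](C)(C)C(C)(C)C)cc2O[Si](C)(C)C(C)(C)C)C1(CC=C(C)C)c1ccoc1 | intermediate
21 | (3Z)-3-(3-Ar-propyl)-4-(furan-3-yl)-7-methylocta-1,3,6-trien-1-one, furyl cis to the ketenyl group (not isolated) | O=C=C/C(CCCc1cc(C(C)(C)C=C)c(O[Si](C)(C)C(C)(C)C)cc1O[Si](C)(C)C(C)(C)C)=C(/CC=C(C)C)c1ccoc1 | intermediate
22 | 5-(3-Ar-propyl)-4-(3-methylbut-2-en-1-yl)-1-benzofuran-7(7aH)-one (racemic, not isolated) | O=C1C=C(CCCc2cc(C(C)(C)C=C)c(O[Si](C)(C)C(C)(C)C)cc2O[Si](C)(C)C(C)(C)C)C(CC=C(C)C)=C2C=COC12 | intermediate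
23 | 5-(3-Ar-propyl)-4-(3-methylbut-2-en-1-yl)-1-benzofuran-7-ol | Oc1cc(CCCc2cc(C(C)(C)C=C)c(O[Si](C)(C)C(C)(C)C)cc2O[Si](C)(C)C(C)(C)C)c(CC=C(C)C)c2ccoc12 | intermediate
24 | 4-{3-[7-hydroxy-4-(3-methylbut-2-en-1-yl)-1-benzofuran-5-yl]propyl}-6-(2-methylbut-3-en-2-yl)benzene-1,3-diol (CNP0288359.0) | C=CC(C)(C)c1cc(CCCc2cc(O)c3occc3c2CC=C(C)C)c(O)cc1O | target

## Step count

Total step count: 12.
Longest linear sequence: 10 (steps 1–7, then 10–12). Steps 8–9 form the short branch.

## Steps most likely to fail

**1. Step 10.**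
- **What may go wrong:** the keteniminium ion may be captured by the furan or prenyl π systems of a second amide molecule, or by the vinyl group of the alkyne partner. The sluggish, non-excess terminal alkyne would then lose the competition. Premature electrocyclic opening of the iminium salt is a second concern.
- **Fallback:** it sets out from 17, uses aldehyde 7 and returns at 24; the fragment union is moved away from the cycloaddition.
  - Amide 17 is activated as in step 10, but the cation is intercepted by inexpensive 4-bromobut-1-yne in large excess. This gives 3-(2-bromoethyl)-4-(furan-3-yl)-4-(3-methylbut-2-en-1-yl)cyclobut-2-en-1-one F1.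
  - Thermolysis as in step 11 gives 5-(2-bromoethyl)-4-(3-methylbut-2-en-1-yl)-1-benzofuran-7-ol F2.
  - Silylation (TBSCl, imidazole) gives [5-(2-bromoethyl)-4-(3-methylbut-2-en-1-yl)-1-benzofuran-7-yloxy](tert-butyl)dimethylsilane F3.
  - Magnesium insertion gives the corresponding 2-arylethylmagnesium bromide F4, and its addition to 7 gives the racemic diarylpropanol F5.
  - Ionic hydrogenation (Et3SiH, CF3CO2H, −40 °C) should proceed at a temperature where the trisubstituted alkene is not protonated at a competitive rate. It gives the tris-silyl ether of the target F6, and Bu4NF/AcOH converts this into 24.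

**2. Step 11.**
- **What may go wrong:** material may leak through prenyl-inward ring opening, followed by intramolecular ketene–alkene cycloaddition or a 1,5-hydrogen shift. Acylation of the product phenol by the ketene is a second loss channel.
- **Fallback:** it sets out from 15, uses alkyne 12 and returns at 23; the prenyl group is kept out of the thermolysis.
  - Unalkylated amide 15 and 12 are combined under the conditions of step 10. This gives 3-(3-Ar-propyl)-4-(furan-3-yl)cyclobut-2-en-1-one F7, the 4-H, 4-heteroaryl type for which the ring expansion is best documented.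
  - Heating gives 5-(3-Ar-propyl)-1-benzofuran-7-ol F8.
  - Bromination para to the phenol (NBS, MeCN, −20 °C) gives 4-bromo-5-(3-Ar-propyl)-1-benzofuran-7-ol F9.
  - A neutral Stille coupling with tributyl(3-methylbut-2-en-1-yl)stannane (Pd(PPh3)4, DMF, 90 °C) attaches the linear prenyl group and gives 23.

**3. Step 3.**
- **What may go wrong:** site selectivity between C3 and C5 may be incomplete. An abnormal Claisen rearrangement or cyclisation of the freed ortho-allyl phenol may follow, and the prenyl group may be lost thermally.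
- **Fallback:** it sets out from 1 and returns at 7; the quaternary benzylic carbon is made by cross-coupling instead of a sigmatropic shift.
  - Bromination of 1 (Br2, AcOH) at C5 gives 5-bromo-2,4-dihydroxybenzaldehyde F10.
  - Double silylation gives 5-bromo-2,4-bis(tert-butyldimethylsilyloxy)benzaldehyde F11.
  - A branch-selective Suzuki–Miyaura coupling with 3-methylbut-2-en-1-ylboronic acid pinacol ester forms the C–C bond at the γ-carbon of the allyl boronate and gives 7. Conditions are Pd(OAc)2, a bulky biaryl phosphine, K3PO4 and aqueous MeCN. Any phenol bared by the base is resilylated with TBSCl.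

## Further compounds

F1 | step 10 | 3-(2-bromoethyl)-4-(furan-3-yl)-4-(3-methylbut-2-en-1-yl)cyclobut-2-en-1-one (racemic) | O=C1C=C(CCBr)C1(CC=C(C)C)c1ccoc1
F2 | step 10 | 5-(2-bromoethyl)-4-(3-methylbut-2-en-1-yl)-1-benzofuran-7-ol | Oc1cc(CCBr)c(CC=C(C)C)c2ccoc12
F3 | step 10 | [5-(2-bromoethyl)-4-(3-methylbut-2-en-1-yl)-1-benzofuran-7-yloxy](tert-butyl)dimethylsilane | CC(C)(C)[Si](C)(C)Oc1cc(CCBr)c(CC=C(C)C)c2ccoc12
F4 | step 10 | {2-[7-(tert-butyldimethylsilyloxy)-4-(3-methylbut-2-en-1-yl)-1-benzofuran-5-yl]ethyl}magnesium bromide | CC(C)(C)[Si](C)(C)Oc1cc(CC[Mg]Br)c(CC=C(C)C)c2ccoc12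
F5 | step 10 | 1-Ar-3-[7-(tert-butyldimethylsilyloxy)-4-(3-methylbut-2-en-1-yl)-1-benzofuran-5-yl]propan-1-ol (racemic) | OC(CCc1cc(O[Si](C)(C)C(C)(C)C)c2occc2c1CC=C(C)C)c1cc(C(C)(C)C=C)c(O[Si](C)(C)C(C)(C)C)cc1O[Si](C)(C)C(C)(C)C
F6 | step 10 | tris(tert-butyldimethylsilyl) ether of 24 | C=CC(C)(C)c1cc(CCCc2cc(O[Si](C)(C)C(C)(C)C)c3occc3c2CC=C(C)C)c(O[Si](C)(C)C(C)(C)C)cc1O[Si](C)(C)C(C)(C)C
F7 | step 11 | 3-(3-Ar-propyl)-4-(furan-3-yl)cyclobut-2-en-1-one (racemic) | O=C1C=C(CCCc2cc(C(C)(C)C=C)c(O[Si](C)(C)C(C)(C)C)cc2O[Si](C)(C)C(C)(C)C)C1c1ccoc1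
F8 | step 11 | 5-(3-Ar-propyl)-1-benzofuran-7-ol | Oc1cc(CCCc2cc(C(C)(C)C=C)c(O[Si](C)(C)C(C)(C)C)cc2O[Si](C)(C)C(C)(C)C)cc2ccoc12
F9 | step 11 | 4-bromo-5-(3-Ar-propyl)-1-benzofuran-7-ol | Oc1cc(CCCc2cc(C(C)(C)C=C)c(O[Si](C)(C)C(C)(C)C)cc2O[Si](C)(C)C(C)(C)C)c(Br)c2ccoc12
F10 | step 3 | 5-bromo-2,4-dihydroxybenzaldehyde | O=Cc1cc(Br)c(O)cc1O
F11 | step 3 | 5-bromo-2,4-bis(tert-butyldimethylsilyloxy)benzaldehyde | O=Cc1cc(Br)c(O[Si](C)(C)C(C)(C)C)cc1O[Si](C)(C)C(C)(C)C
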